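**Plan**

1. Retrosynthetic cuts (dihydronaphthalene numbering; ring A = benzo ring, ring B = dihydro ring, ring C = aryl on C1, rings D and E = the two 4-hydroxyphenyl ketone rings): first C1–C2 of ring B, then the C3=C4 olefin (Wittig), then the C1–C8a aryl–carbinol bond (directed ortho-lithiation and aldehyde addition), then the olefin of a symmetrical 1,2-diaroylethylene (aldol condensation).
2. Forward: the ring C aldehyde (from 2,3,4-trihydroxybenzaldehyde) and the ring A aldehyde (from 5-hydroxyvanillin) are joined at C1 and isolated as a lactol. A phosphine-mediated Wittig reaction with the diaroylethylene then adds C2, C3, C4 and rings D and E. Desilylation frees O6–H, ring B is closed last, and five methoxymethyl (MOM) groups are removed.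
3. Enabling feature: the 6-hydroxyl of ring A is para to C8a, the ring carbon that carries C1, so the benzhydrol can lose water to a para-quinone methide (C1=C8a). The C2 methylene is alpha to an aroyl group and vinylogous through C3=C4–C4a to the quinone methide carbonyl, so one proton shift gives the ring A ortho-quinodimethane C1=C8a–C4a=C4–C3=C2. This hexatriene closes by 6π electrocyclisation to ring B and rearomatises ring A.
4. Stereochemistry: no stereocentre is carried into the key step; the racemic carbinol, the lactol diastereomers and the olefin isomers all converge on planar intermediates. C1 and C2 arise together, cis by disrotatory closure of the out,out triene and (1S,2S) through a chiral phosphoric acid.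
5. Protecting groups: MOM on five phenols and triisopropylsilyl (TIPS) on O6, the latter removed just before the key step.

Key step: step 10

Assumption: the target SMILES is read as the cis (1S,2S) isomer, with ring C on C1 and the aroyl group on C2 on the same face. The sense of induction of the acid in step 10 cannot be predicted with certainty, so the enantiomer that proves to give the (1S,2S) product is to be used.

**Route**

Step 1
Reactants: 1 2,3,4-trihydroxybenzaldehyde
Product: 2 2-hydroxy-3,4-bis(methoxymethoxy)benzaldehyde
Conditions: MOMCl (2.2 equiv), i-Pr2NEt, CH2Cl2, 0 °C → rt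
Reagents that add atoms: chloromethyl methyl ether, COCCl
Why: Williamson-type MOM ether formation, in which the 2-hydroxyl is locked in a hydrogen bond to the formyl group and is the least nucleophilic, so two equivalents of the chloride should cap only O3 and O4.

Step 2
Reactants: 2 2-hydroxy-3,4-bis(methoxymethoxy)benzaldehyde
Product: 3 2-methoxy-3,4-bis(methoxymethoxy)benzaldehyde
Conditions: MeI, K2CO3, DMF, 40 °C
Reagents that add atoms: iodomethane, CI
Why: Williamson O-methylation of the remaining chelated phenol in a polar aprotic solvent installs the 2-methoxy group of ring C.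

Step 3
Reactants: 4 3,4-dihydroxy-5-methoxybenzaldehyde (5-hydroxyvanillin)
Product: 5 3-hydroxy-5-methoxy-4-(methoxymethoxy)benzaldehyde
Conditions: MOMCl (1.0 equiv), K2CO3 (1.0 equiv), acetone, 0 °C → rt
Reagents that add atoms: chloromethyl methyl ether, COCCl
Why: regioselective Williamson O-alkylation, in which the 4-hydroxyl para to the formyl group is the most acidic and the only one ionised by one equivalent of carbonate, so the MOM group should go to the future O7 and leave the future O6 hydroxyl free.

Step 4
Reactants: 5 3-hydroxy-5-methoxy-4-(methoxymethoxy)benzaldehyde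
Product: 6 3-methoxy-4-(methoxymethoxy)-5-[(triisopropylsilyl)oxy]benzaldehyde
Conditions: TIPSCl, imidazole, DMF, rt
Reagents that add atoms: chlorotriisopropylsilane, CC(C)[Si](Cl)(C(C)C)C(C)C
Why: standard phenol silylation; the bulky, non-coordinating TIPS ether marks the oxygen that must later be free and shields its ortho position against lithiation.

Step 5
Reactants: 6 3-methoxy-4-(methoxymethoxy)-5-[(triisopropylsilyl)oxy]benzaldehyde; 3 2-methoxy-3,4-bis(methoxymethoxy)benzaldehyde
Product: 10 lactol 3-[2-methoxy-3,4-bis(methoxymethoxy)phenyl]-4-methoxy-5-(methoxymethoxy)-6-[(triisopropylsilyl)oxy]-1,3-dihydro-2-benzofuran-1-ol (racemic diastereomer mixture), via lithium alpha-amino alkoxide 7 (not isolated), via aryllithium 8 (not isolated), via dilithium dialkoxide 9 (not isolated)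
Conditions: LiN(Me)CH2CH2NMe2 (from MeNHCH2CH2NMe2 + n-BuLi), THF, −20 °C; n-BuLi (1.2 equiv), −20 °C; then 3, −78 → 0 °C; aq NH4Cl
Reagents that add atoms: none
Why: alpha-amino alkoxide-directed ortho-lithiation followed by 1,2-addition to an aldehyde, in which the in situ hemiaminal alkoxide masks the formyl group and, together with the neighbouring methoxy group, directs lithiation to the carbon between them (the other ortho position is flanked by the silyl ether), the aryllithium adds to the non-enolisable aldehyde 3 to make the C1–C8a bond, and aqueous NH4Cl hydrolyses the amino alkoxide with loss of the diamine, so that the adduct is isolated in its ring-closed lactol form with the new carbinol oxygen bound to the former formyl carbon; the carbinol centre is formed racemic on purpose because it is erased in step 10.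

Step 6
Reactants: 11 4-hydroxyphenylglyoxal hydrate; 12 4'-hydroxyacetophenone
Product: 14 (E)-1,4-bis(4-hydroxyphenyl)but-2-ene-1,4-dione, via aldol adduct 13 (not isolated)
Conditions: TsOH·H2O (cat.), 1,4-dioxane, 90 °C
Reagents that add atoms: none
Why: acid-catalysed crossed aldol condensation, in which only the acetophenone can enolise and the aldehyde carbon of the glyoxal is the most electrophilic carbonyl, so dehydration of the aldol should give the conjugated enedione as the more stable E isomer.

Step 7
Reactants: 14 (E)-1,4-bis(4-hydroxyphenyl)but-2-ene-1,4-dione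
Product: 15 (E)-1,4-bis[4-(methoxymethoxy)phenyl]but-2-ene-1,4-dione
Conditions: MOMCl (2.4 equiv), i-Pr2NEt, CH2Cl2, 0 °C → rt
Reagents that add atoms: chloromethyl methyl ether, COCCl
Why: standard MOM protection of the two para-acyl phenols with a hindered tertiary amine that does not add to the enedione.

Step 8
Reactants: 10 lactol from step 5; 15 (E)-1,4-bis[4-(methoxymethoxy)phenyl]but-2-ene-1,4-dione
Product: 18 (E)-2-{2-[hydroxy(2-methoxy-3,4-bis(methoxymethoxy)phenyl)methyl]-3-methoxy-4-(methoxymethoxy)-5-[(triisopropylsilyl)oxy]benzylidene}-1,4-bis[4-(methoxymethoxy)phenyl]butane-1,4-dione (racemic), via hydroxy aldehyde 16 (not isolated), via phosphorus ylide 17 (not isolated)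
Conditions: PPh3 (1.2 equiv), toluene, 90 °C
Reagents that add atoms: none
Why: phosphine-mediated Wittig olefination of a lactol, in which conjugate addition of PPh3 to the enedione and proton transfer give the keto-stabilised ylide 17, the lactol opens by ring-chain tautomerism to the hydroxy aldehyde 16, and their condensation installs C2, C3=C4 and both aroyl groups at once; the stabilised ylide should give the E olefin (ring A cis to the C2 methylene), and this geometry is in any case not carried past step 10.

Step 9
Reactants: 18 silyl ether from step 8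
Product: 19 (E)-2-{5-hydroxy-2-[hydroxy(2-methoxy-3,4-bis(methoxymethoxy)phenyl)methyl]-3-methoxy-4-(methoxymethoxy)benzylidene}-1,4-bis[4-(methoxymethoxy)phenyl]butane-1,4-dione (racemic)
Conditions: Bu4NF (1.1 equiv), AcOH (1.1 equiv), THF, 0 °C
Reagents that add atoms: none
Why: fluoride-induced cleavage of the aryl silyl ether, buffered with acetic acid so that the carbinol does not add to the enone (oxa-Michael) and the diketone is not enolised, while the MOM acetals are inert.

Step 10
Reactants: 19 phenolic benzhydrol from step 9
Product: 22 [(1S,2S)-6-hydroxy-8-methoxy-1-[2-methoxy-3,4-bis(methoxymethoxy)phenyl]-7-(methoxymethoxy)-1,2-dihydronaphthalene-2,3-diyl]bis{[4-(methoxymethoxy)phenyl]methanone}, via para-quinone methide 20 (not isolated), via ortho-quinodimethane 21 (not isolated)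
Conditions: 3,3'-bis(2,4,6-triisopropylphenyl)-1,1'-binaphthyl-2,2'-diyl hydrogen phosphate (TRIP, 10 mol %, the enantiomer that furnishes 22), 4 Å MS, toluene, 0 °C → rt, Ar
Reagents that add atoms: none
Why: Proposed new method: the chiral phosphoric acid should dehydrate the 4-hydroxybenzhydrol to the para-quinone methide 20 (C1=C8a, O6 carbonyl) and then shuttle one proton from the doubly activated C2 methylene to O6, which gives the 6-hydroxy ortho-quinodimethane 21, a hexatriene C1=C8a–C4a=C4–C3=C2 that closes thermally and rearomatises ring A in the same event. The closest known reaction types are the phosphoric-acid-catalysed enantioselective 1,6-additions to para-quinone methides made in situ from para-hydroxybenzyl alcohols, Brønsted-acid-catalysed asymmetric 6π electrocyclisations, and the spontaneous 6π closure of alpha-vinyl ortho-quinodimethanes to 1,2-dihydronaphthalenes. Ring B, the only ring formed, closes by a thermal disrotatory 6π electrocyclisation (in polar terms a 6-endo-trig vinylogous Michael addition of the C2 dienol carbon to C1). C1 and C2 are created together: their cis relation is set by orbital symmetry, because ring C on C1 and the aroyl group on C2 both take the outside positions of the triene termini (an inside group would collide with the other terminus in the helical transition state), and the absolute sense (1S,2S) is set by the catalyst, which is hydrogen-bonded to O6–H and to an aroyl carbonyl of the acid-activated 1,2-diacyl triene and so fixes its helicity. The step needs C-alkylation at C2 instead of oxa-Michael or five-membered closures, cis selectivity and face selectivity; the first is secured by the single free phenol para to C8a and by the acidity of C2–H (alpha to an aroyl group and vinylogous to the quinone methide), the second by the concerted closure, the third by the catalyst. The racemic carbinol, both olefin isomers and any ring-chain (phthalan) isomer of 19 should converge, since all of them ionise to the same planar 20 and 21.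

Step 11
Reactants: 22 protected cis-dihydronaphthalene from step 10
Product: 23 target
Conditions: HCl (1.25 M in MeOH), THF, 0 °C → rt
Reagents that add atoms: none
Why: acid-catalysed transacetalisation of the five MOM ethers to dimethoxymethane in methanol, under mild protic conditions that leave the two methyl ethers in place and should not enolise the ketone alpha to C2, so that C1 and C2 stay untouched.

**Compound list**

1 | 2,3,4-trihydroxybenzaldehyde | O=Cc1ccc(O)c(O)c1O | starting material
2 | 2-hydroxy-3,4-bis(methoxymethoxy)benzaldehyde | O=Cc1ccc(OCOC)c(OCOC)c1O | intermediate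
3 | 2-methoxy-3,4-bis(methoxymethoxy)benzaldehyde (ring C aldehyde) | O=Cc1ccc(OCOC)c(OCOC)c1OC | intermediate
4 | 3,4-dihydroxy-5-methoxybenzaldehyde (5-hydroxyvanillin) | COc1cc(C=O)cc(O)c1O | starting material
5 | 3-hydroxy-5-methoxy-4-(methoxymethoxy)benzaldehyde | COCOc1c(O)cc(C=O)cc1OC | intermediate
6 | 3-methoxy-4-(methoxymethoxy)-5-[(triisopropylsilyl)oxy]benzaldehyde (ring A aldehyde) | COCOc1c(O[Si](C(C)C)(C(C)C)C(C)C)cc(C=O)cc1OC | intermediate
7 | lithium alpha-amino alkoxide of 6 with N,N,N'-trimethylethylenediamine (racemic, not isolated) | [Li]OC(N(C)CCN(C)C)c1cc(OC)c(OCOC)c(O[Si](C(C)C)(C(C)C)C(C)C)c1 | intermediate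
8 | aryllithium: 7 lithiated at the ring carbon between the hemiaminal carbon and the methoxy group (racemic, not isolated) | [Li]OC(N(C)CCN(C)C)c1cc(O[Si](C(C)C)(C(C)C)C(C)C)c(OCOC)c(OC)c1[Li] | intermediate
9 | dilithium dialkoxide, adduct of 8 and 3 (diastereomer mixture, not isolated) | [Li]OC(N(C)CCN(C)C)c1cc(O[Si](C(C)C)(C(C)C)C(C)C)c(OCOC)c(OC)c1C(O[Li])c1ccc(OCOC)c(OCOC)c1OC | intermediate
10 | 3-[2-methoxy-3,4-bis(methoxymethoxy)phenyl]-4-methoxy-5-(methoxymethoxy)-6-[(triisopropylsilyl)oxy]-1,3-dihydro-2-benzofuran-1-ol (lactol, racemic diastereomer mixture) | OC1OC(c2ccc(OCOC)c(OCOC)c2OC)c2c(OC)c(OCOC)c(O[Si](C(C)C)(C(C)C)C(C)C)cc12 | intermediate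
11 | 4-hydroxyphenylglyoxal hydrate (2,2-dihydroxy-1-(4-hydroxyphenyl)ethan-1-one) | OC(O)C(=O)c1ccc(O)cc1 | starting material
12 | 4'-hydroxyacetophenone | CC(=O)c1ccc(O)cc1 | starting material
13 | 2-hydroxy-1,4-bis(4-hydroxyphenyl)butane-1,4-dione (aldol adduct, racemic, not isolated) | OC(CC(=O)c1ccc(O)cc1)C(=O)c1ccc(O)cc1 | intermediate
14 | (E)-1,4-bis(4-hydroxyphenyl)but-2-ene-1,4-dione | O=C(/C=C/C(=O)c1ccc(O)cc1)c1ccc(O)cc1 | intermediate
15 | (E)-1,4-bis[4-(methoxymethoxy)phenyl]but-2-ene-1,4-dione | COCOc1ccc(cc1)C(=O)/C=C/C(=O)c1ccc(OCOC)cc1 | intermediate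
16 | 2-[hydroxy(2-methoxy-3,4-bis(methoxymethoxy)phenyl)methyl]-3-methoxy-4-(methoxymethoxy)-5-[(triisopropylsilyl)oxy]benzaldehyde (racemic, open-chain tautomer of lactol 10, not isolated) | COCOc1ccc(C(O)c2c(OC)c(OCOC)c(O[Si](C(C)C)(C(C)C)C(C)C)cc2C=O)c(OC)c1OCOC | intermediate
17 | 1,4-bis[4-(methoxymethoxy)phenyl]-2-(triphenyl-lambda5-phosphanylidene)butane-1,4-dione (ylide, not isolated) | COCOc1ccc(cc1)C(=O)CC(=P(c1ccccc1)(c1ccccc1)c1ccccc1)C(=O)c1ccc(OCOC)cc1 | intermediate
18 | (E)-2-{2-[hydroxy(2-methoxy-3,4-bis(methoxymethoxy)phenyl)methyl]-3-methoxy-4-(methoxymethoxy)-5-[(triisopropylsilyl)oxy]benzylidene}-1,4-bis[4-(methoxymethoxy)phenyl]butane-1,4-dione (racemic) | COCOc1ccc(C(O)c2c(OC)c(OCOC)c(O[Si](C(C)C)(C(C)C)C(C)C)cc2/C=C(\CC(=O)c2ccc(OCOC)cc2)C(=O)c2ccc(OCOC)cc2)c(OC)c1OCOC | intermediate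
19 | (E)-2-{5-hydroxy-2-[hydroxy(2-methoxy-3,4-bis(methoxymethoxy)phenyl)methyl]-3-methoxy-4-(methoxymethoxy)benzylidene}-1,4-bis[4-(methoxymethoxy)phenyl]butane-1,4-dione (racemic) | COCOc1ccc(C(O)c2c(OC)c(OCOC)c(O)cc2/C=C(\CC(=O)c2ccc(OCOC)cc2)C(=O)c2ccc(OCOC)cc2)c(OC)c1OCOC | intermediate
20 | para-quinone methide from 19: ring A as cyclohexadienone with O6 carbonyl, exocyclic C1=C8a carrying ring C syn to C8, E enone side chain on C4a (not isolated) | O=C1C=C(/C=C(\CC(=O)c2ccc(OCOC)cc2)C(=O)c2ccc(OCOC)cc2)\C(=C\c2ccc(OCOC)c(OCOC)c2OC)C(OC)=C1OCOC | intermediate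
21 | 6-hydroxy ortho-quinodimethane: exocyclic C1=C8a and C4=C4a on ring A, C2=C3 bearing both aroyl groups, ring C and the C2 aroyl group outside (not isolated) | OC1=C/C(=C/C(C(=O)c2ccc(OCOC)cc2)=C/C(=O)c2ccc(OCOC)cc2)/C(=C/c2ccc(OCOC)c(OCOC)c2OC)C(OC)=C1OCOC | intermediate
22 | [(1S,2S)-6-hydroxy-8-methoxy-1-[2-methoxy-3,4-bis(methoxymethoxy)phenyl]-7-(methoxymethoxy)-1,2-dihydronaphthalene-2,3-diyl]bis{[4-(methoxymethoxy)phenyl]methanone} (cis) | COc1c([C@H]2c3c(cc(O)c(OCOC)c3OC)C=C(C(=O)c3ccc(OCOC)cc3)[C@H]2C(=O)c2ccc(OCOC)cc2)ccc(OCOC)c1OCOC | intermediate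
23 | [(1S,2S)-1-(3,4-dihydroxy-2-methoxyphenyl)-6,7-dihydroxy-8-methoxy-1,2-dihydronaphthalene-2,3-diyl]bis[(4-hydroxyphenyl)methanone] | COc1c([C@H]2c3c(cc(O)c(O)c3OC)C=C(C(=O)c3ccc(O)cc3)[C@H]2C(=O)c2ccc(O)cc2)ccc(O)c1O | target

**Step count and risks**

Total steps: 11. Longest linear sequence: 7 steps (steps 3, 4, 5, 8, 9, 10, 11 from 4; equally steps 1, 2, 5, 8, 9, 10, 11 from 1).

Steps most likely to fail:

Step 10. Face discrimination may be weak because the acid binds at O6–H and a carbonyl, far from the forming C1–C2 bond. A stepwise ionic closure may also compete with the concerted one and erode the cis relation. Fallback: from 19 the same dehydrative cyclisation is run with an achiral acid (diphenyl phosphate, (PhO)2P(O)OH, toluene, rt). This is acid-promoted para-quinone methide formation followed by intramolecular 1,6-addition of the ketone enol. It should give the racemic cis compound, that is 22 together with its mirror image, the (1R,2R)-dihydronaphthalene F1. Preparative HPLC on a chiral stationary phase (amylose tris(3,5-dimethylphenylcarbamate)) then separates the two and delivers 22, where the route is rejoined.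

Step 8. The olefination may stall because the alpha-branched keto-stabilised ylide is a weak nucleophile and the aldehyde is largely masked as the lactol. The phosphine may also trigger conjugate additions to the enedione. Fallback: from 15, conjugate reduction of the enedione (zinc dust, AcOH, THF, rt) should give the saturated diketone 1,4-bis[4-(methoxymethoxy)phenyl]butane-1,4-dione F2. Its crossed aldol condensation with lactol 10 (piperidinium acetate, toluene, 4 Å MS, 80 °C) should give the same benzylidene diketone. The diketone is symmetrical, so there is no regiochemical question, and the route is rejoined at 18.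

Step 11. Protic acid may enolise the ketone alpha to C2 before all five acetals are cleaved, which would epimerise the cis compound to the trans isomer. Fallback: from 22, non-protic silyl transfer (TMSOTf, 2,2'-bipyridyl, CH2Cl2, 0 °C) should convert every aryl MOM ether and the free phenol into trimethylsilyl ethers and give the hexakis(trimethylsilyl) ether F3. Hydrolysis with water at pH 7 in MeOH at rt then releases the six phenols and gives 23.

**Further compounds**

F1 | step 10 | [(1R,2R)-6-hydroxy-8-methoxy-1-[2-methoxy-3,4-bis(methoxymethoxy)phenyl]-7-(methoxymethoxy)-1,2-dihydronaphthalene-2,3-diyl]bis{[4-(methoxymethoxy)phenyl]methanone} (enantiomer of 22) | COc1c([C@@H]2c3c(cc(O)c(OCOC)c3OC)C=C(C(=O)c3ccc(OCOC)cc3)[C@@H]2C(=O)c2ccc(OCOC)cc2)ccc(OCOC)c1OCOC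
F2 | step 8 | 1,4-bis[4-(methoxymethoxy)phenyl]butane-1,4-dione | COCOc1ccc(cc1)C(=O)CCC(=O)c1ccc(OCOC)cc1
F3 | step 11 | hexakis(trimethylsilyl) ether of 23, (1S,2S) | COc1c([C@H]2c3c(cc(O[Si](C)(C)C)c(O[Si](C)(C)C)c3OC)C=C(C(=O)c3ccc(O[Si](C)(C)C)cc3)[C@H]2C(=O)c2ccc(O[Si](C)(C)C)cc2)ccc(O[Si](C)(C)C)c1O[Si](C)(C)C
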